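## Retrosynthetic overview
1. Cut the CH2 bridge last. This gives the (R)-dihydrobenzofuran acetophenone, formaldehyde and 6-ethyl-4-hydroxy-5-methyl-2-pyrone.
2. Open the dihydrofuran ring at O–C2' to give C-geranyl phloroacetophenone. The forward step is a direct enantioselective dehydrogenative closure that mimics the oxidative cyclase. It needs no epoxide, alcohol or dehydration, and it sets (R) and the exo-methylene together.
3. C-geranyl phloroacetophenone comes from phloroacetophenone and geranyl bromide, the laboratory form of aromatic prenyl transfer.
4. The pyrone ring comes from lactonisation of the linear triketide, which is built by a Claisen condensation of methyl 3-oxopentanoate with a propionyl unit.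
5. Ring order: the benzene ring is bought, the dihydrofuran ring is formed in step 2, the pyrone ring is formed in parallel in step 3, and the halves are joined in step 4.

Assumption: the sense of induction in step 2 is extrapolated from 2-methyl-substituted o-allylphenols. The boxax ligand is a known compound, is not counted as a step, and its mirror image would be used if the (S)-product were obtained.

## Route

Step 1
Reactants: 1 2,4,6-trihydroxyacetophenone (phloroacetophenone); 2 geranyl bromide
Product: 3 3-geranyl-2,4,6-trihydroxyacetophenone (E-alkene retained)
Conditions: 1 (2 equiv), 2 (1 equiv), K2CO3 (1 equiv), acetone, reflux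
Reagents that add atoms: none
Why: The phloroglucinol mono-anion is an ambident vinylogous enolate that attacks the soft allylic bromide at carbon (SN2 C-alkylation of a phenolate), the two free ring carbons are equivalent, and the excess of cheap 1 suppresses double and O-alkylation.

Step 2
Reactants: 3 3-geranyl-2,4,6-trihydroxyacetophenone
Product: 4 1-[(2R)-4,6-dihydroxy-2-(6-methylhepta-1,5-dien-2-yl)-2,3-dihydro-1-benzofuran-5-yl]ethan-1-one
Conditions: Pd(OCOCF3)2 (10 mol %), (R,R)-ip-boxax [(R)-2,2'-bis((4R)-4-isopropyl-4,5-dihydrooxazol-2-yl)-1,1'-binaphthyl] (20 mol %), 2,6-dimethyl-1,4-benzoquinone (2 equiv), MeOH, 40–60 °C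
Reagents that add atoms: none
Why: Proposed new method: the free and most acidic 4-OH (para to the acetyl) binds the divalent palladium–boxax complex, whereas the two ortho-OH groups can only form O,O-chelates with the acetyl group that leave no site for the alkene; chloride-free conditions enforce inner-sphere syn-oxypalladation of the neighbouring C2'=C3' bond, which closes 5-exo for geometric reasons (O to C2', Pd to tertiary C3') on the Re face of C2' chosen by the C2-symmetric ligand and so sets (R); β-hydride elimination into the least hindered C3'-methyl group then releases the 1,1-disubstituted alkene and the hindered quinone reoxidises zerovalent palladium without arylating the free ring carbon; the closest known reaction type is the asymmetric Wacker-type oxidative cyclisation of tri- and tetrasubstituted o-allylphenols to 2-alkenyl-2,3-dihydrobenzofurans, in which tertiary C–Pd intermediates, elimination into a methyl group and configurationally stable allylic aryl ether products are established, and the new elements are the C2'-unsubstituted geranyl pattern, the unprotected acylphloroglucinol and the bystander trisubstituted alkene.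

Step 3
Reactants: 5 methyl 3-oxopentanoate; 6 N-methoxy-N-methylpropanamide
Product: 8 6-ethyl-4-hydroxy-5-methyl-2H-pyran-2-one, via methyl 4-methyl-3,5-dioxoheptanoate 7 (not isolated)
Conditions: LiN(iPr)2 (commercial solution, 2.2 equiv), THF, −78 to 0 °C; 6, −78 °C to rt; AcOH (2.2 equiv); solvent switch to toluene in the same flask, 1,8-diazabicyclo[5.4.0]undec-7-ene (DBU, 1 equiv), reflux; acidic work-up
Reagents that add atoms: none
Why: γ-Acylation of the β-keto ester dianion (a Claisen condensation, in which the Weinreb chelate prevents over-addition and proton exchange) builds the same linear triketide as the polyketide pathway, and DBU then drives enol lactonisation with loss of methanol to the stable 4-hydroxy-2-pyrone, in which no stereocentre remains.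

Step 4
Reactants: 4 (R)-dihydrobenzofuran acetophenone; 8 6-ethyl-4-hydroxy-5-methyl-2H-pyran-2-one
Product: 10 3-{[(2R)-5-acetyl-4,6-dihydroxy-2-(6-methylhepta-1,5-dien-2-yl)-2,3-dihydro-1-benzofuran-7-yl]methyl}-6-ethyl-4-hydroxy-5-methyl-2H-pyran-2-one (target), via 6-ethyl-5-methyl-3-methylidenepyran-2,4-dione 9 (not isolated)
Conditions: 4 (1 equiv), 8 (3 equiv), aq. CH2O (37 %, 2 equiv, slow addition), ethylenediammonium diacetate (10 mol %), MeOH–CH2Cl2, rt
Reagents that add atoms: formaldehyde, C=O
Why: Knoevenagel condensation of 8 with formaldehyde gives the strongly electrophilic methylidene-dione 9, which is trapped in a Michael/Friedel–Crafts addition by C7, the only free and doubly activated ring carbon of 4 (three-component carba-Betti-type methylene bridging); the near-neutral conditions leave the allylic aryl ether stereocentre and both alkenes untouched, and the excess of cheap 8 channels all of 4 into the heterodimer.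

## Compound list
1 | 1-(2,4,6-trihydroxyphenyl)ethan-1-one (phloroacetophenone) | CC(=O)c1c(O)cc(O)cc1O | starting material
2 | (2E)-1-bromo-3,7-dimethylocta-2,6-diene (geranyl bromide) | CC(C)=CCC/C(C)=C/CBr | starting material
3 | 1-{3-[(2E)-3,7-dimethylocta-2,6-dien-1-yl]-2,4,6-trihydroxyphenyl}ethan-1-one | CC(=O)c1c(O)cc(O)c(C/C=C(C)/CCC=C(C)C)c1O | intermediate
4 | 1-[(2R)-4,6-dihydroxy-2-(6-methylhepta-1,5-dien-2-yl)-2,3-dihydro-1-benzofuran-5-yl]ethan-1-one | C=C(CCC=C(C)C)[C@H]1Cc2c(O)c(C(C)=O)c(O)cc2O1 | intermediate
5 | methyl 3-oxopentanoate | CCC(=O)CC(=O)OC | starting material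
6 | N-methoxy-N-methylpropanamide | CCC(=O)N(C)OC | starting material
7 | methyl 4-methyl-3,5-dioxoheptanoate (not isolated; C4 racemic and enolised) | CCC(=O)C(C)C(=O)CC(=O)OC | intermediate
8 | 6-ethyl-4-hydroxy-5-methyl-2H-pyran-2-one | CCc1oc(=O)cc(O)c1C | intermediate
9 | 6-ethyl-5-methyl-3-methylidenepyran-2,4-dione (not isolated) | C=C1C(=O)OC(CC)=C(C)C1=O | intermediate
10 | 3-{[(2R)-5-acetyl-4,6-dihydroxy-2-(6-methylhepta-1,5-dien-2-yl)-2,3-dihydro-1-benzofuran-7-yl]methyl}-6-ethyl-4-hydroxy-5-methyl-2H-pyran-2-one | C=C(CCC=C(C)C)[C@H]1Cc2c(O)c(C(C)=O)c(O)c(Cc3c(O)c(C)c(CC)oc3=O)c2O1 | target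

## Step count and risks
Total steps: 4. Longest linear sequence: 3 (1 → 3 → 4 → 10). The pyrone 8 is made in parallel in one step.

**Step 2 is the most likely to fail.** There are four risks:
- 6-endo closure to the chromene.
- β-hydride elimination towards C4', or towards C2' to give the benzofuran.
- Sequestration of the catalyst by the hydroxy-ketone chelate.
- Modest ee.

The fallback sets out from 1 and comes back at 4. Compound 1 is monobrominated (N-bromosuccinimide, MeCN, 0 °C) to 1-(3-bromo-2,4,6-trihydroxyphenyl)ethan-1-one F1. F1 is then joined to myrcene in an enantioselective Heck/Tsuji–Trost heteroannulation (Pd2(dba)3, a chiral sulfinamide monophosphine ligand, K2CO3). Zerovalent palladium inserts into the C–Br bond, and the aryl group adds to the unsubstituted vinyl terminus of the diene. The para-phenoxide then closes on the internal terminus of the 2-substituted π-allyl under ligand control. The O–C2' bond is still the ring-closing bond, the exo-methylene is already present in myrcene, and the step count is unchanged.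

**Step 4 is the second risk.** The pyrone may outcompete 4 for 9, so that the pyrone homodimer dominates. The fallback sets out from 8 and comes back at 10. Compound 8 is condensed with formaldehyde and p-toluenesulfinic acid to the bench-stable 6-ethyl-4-hydroxy-5-methyl-3-[(4-methylbenzenesulfonyl)methyl]-2H-pyran-2-one F2. F2 is purified free of 8 and then treated with 4 and NaHCO3 in MeCN. Slow loss of sulfinate releases 9 with no free pyrone present, so C7 of 4 is the only carbon nucleophile available.

**Step 1 is the third risk.** The yield may be low because of O-geranylation and bis-geranylation. The fallback sets out from 1 and comes back at 3. Mitsunobu etherification of the most acidic, non-chelated 4-OH with geraniol (PPh3, DIAD, THF, 0 °C) gives 1-{4-[(2E)-3,7-dimethylocta-2,6-dien-1-yloxy]-2,6-dihydroxyphenyl}ethan-1-one F3. A Bi(OTf)3-catalysed [1,3] O-to-C shift (CH2Cl2, low temperature, tight allyl cation/phenoxide ion pair) then moves the geranyl group to one of the two equivalent ortho carbons to give 3.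

Further compounds
F1 | step 2 | 1-(3-bromo-2,4,6-trihydroxyphenyl)ethan-1-one | CC(=O)c1c(O)cc(O)c(Br)c1O
F2 | step 4 | 6-ethyl-4-hydroxy-5-methyl-3-[(4-methylbenzenesulfonyl)methyl]-2H-pyran-2-one | CCc1oc(=O)c(CS(=O)(=O)c2ccc(C)cc2)c(O)c1C
F3 | step 1 | 1-{4-[(2E)-3,7-dimethylocta-2,6-dien-1-yloxy]-2,6-dihydroxyphenyl}ethan-1-one | CC(=O)c1c(O)cc(OC/C=C(C)/CCC=C(C)C)cc1O
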